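**Assumptions.** Commercial (−)-linalool is the (R)-enantiomer (≥97 % ee). Germacrane numbering (C1–C15) is used for atom labels. The target is (6R,7R,8R,10R), 1E,4Z, a trans-6,12-lactone bearing an 8-tiglate.

## Retrosynthetic overview
1. The dienone comes from oxidation of a C3 carbinol. The ten-membered ring is closed last, at C3–C4, by an electrochemical Ni/Cr coupling of a (Z)-vinyl iodide with an E-enal.
2. The E-enal comes from cross-metathesis on the vinyl carbinol. The trans α-methylene lactone comes from a chair allylboration/lactonisation with (Z)-3-iodobut-2-enal, in which C8 sets C7 and C6.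
3. The (Z)-2-carbomethoxy allylboronate comes from a Negishi coupling on an (E)-α-bromoenoate. That enoate comes from site-selective double olefination of a C7/C1 dialdehyde.
4. The dialdehyde comes from cleavage of a temporary cyclopentene. In that ring the OH and Me faces at C10 are differentiated, so C10 sets C8 by directed reduction.
5. The cyclopentenol comes from RCM of (R)-linalool, the only purchased stereocentre. Ring order: temporary cyclopentene (made, then cleaved), then lactone, then macrocycle.

## Route

**Step 1**
Reactants: 1 (R)-(−)-linalool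
Product: 2 (R)-1-methylcyclopent-2-en-1-ol (isobutene is lost)
Conditions: Hoveyda–Grubbs II (0.2 mol %), neat, 40 °C
Reagents that add atoms: none
Why: Ring-closing metathesis of the 1,6-diene is fast and does not touch C10. It places C1 and C9 in a ring, so the two faces differ as OH versus CH3.

**Step 2**
Reactants: 2
Product: 3 (R)-4-hydroxy-4-methylcyclopent-2-en-1-one
Conditions: undivided cell, RVC(+)/RVC(−), Cl4NHPI (20 mol %), t-BuOOH, pyridine, LiClO4, acetone, rt, constant current
Reagents that add atoms: tert-butyl hydroperoxide, CC(C)(C)OO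
Why: This N-oxyl-mediated electrochemical allylic C–H oxidation has only one allylic CH2 (C8) to attack. The tertiary OH is inert, and the near-neutral medium avoids retro-aldol racemisation.

**Step 3**
Reactants: 3
Product: 4 (1R,4R)-1-methylcyclopent-2-ene-1,4-diol (trans)
Conditions: Me4NBH(OAc)3, MeCN/AcOH, −30 °C
Reagents that add atoms: none
Why: In this Evans–Saksena directed reduction the C10–O-bound borohydride delivers H to the carbonyl on the OH face. The new C8–OH therefore ends trans to C10–OH, which is 8R.

**Step 4**
Reactants: 4; 5 tiglic acid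
Product: 6 (1R,4R)-4-hydroxy-4-methylcyclopent-2-en-1-yl tiglate
Conditions: EDC·HCl, DMAP, CH2Cl2, 0 °C → rt
Reagents that add atoms: tiglic acid, C/C=C(\C)C(=O)O
Why: Steglich esterification acylates the secondary allylic OH only, because the tertiary OH is too hindered. The C–O bond is not broken, so configuration is retained.

**Step 5**
Reactants: 6
Product: 7, the C10 triethylsilyl ether of 6
Conditions: TESOTf, 2,6-lutidine, CH2Cl2, −78 → 0 °C
Reagents that add atoms: triethylsilyl triflate, CC[Si](CC)(CC)OS(=O)(=O)C(F)(F)F
Why: Silylation prevents lactol formation after ring cleavage and makes the C1 terminus much more hindered than C7.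

**Step 6**
Reactants: 7
Product: 8 (2R,4R)-4-methyl-1,5-dioxo-4-(triethylsilyloxy)pentan-2-yl tiglate (C7 and C1 dialdehyde)
Conditions: OsO4 (2 mol %), NaIO4, 2,6-lutidine, dioxane/H2O, rt
Reagents that add atoms: osmium tetroxide, O=[Os](=O)(=O)=O; sodium periodate, [Na+].[O-]I(=O)(=O)=O
Why: Lemieux–Johnson cleavage takes the cis-ring alkene in preference to the electron-poor trisubstituted tiglate alkene. No stereocentre is affected.

**Step 7**
Reactants: 9 methyl bis(2,2,2-trifluoroethyl)phosphonoacetate
Product: 10 methyl bromo[bis(2,2,2-trifluoroethoxy)phosphoryl]acetate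
Conditions: NaOBr, H2O, 0 °C; then SnCl2, EtOH/H2O, 0 °C (the dibromide is not isolated)
Reagents that add atoms: sodium hypobromite, [Na+].[O-]Br
Why: Dibromination followed by selective mono-debromination is the known preparation of this bromo Still–Gennari-type reagent.

**Step 8**
Reactants: 8; 10; 11 methyltriphenylphosphonium bromide
Product: 12 methyl (2E,4R,6R)-2-bromo-6-methyl-4-(tigloyloxy)-6-(triethylsilyloxy)octa-2,7-dienoate
Conditions: 10 (1.0 equiv), t-BuOK, 18-crown-6, THF, −78 °C; then Ph3P=CH2 (from 11/KHMDS), −78 → 0 °C, same flask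
Reagents that add atoms: 10, COC(=O)C(Br)P(=O)(OCC(F)(F)F)OCC(F)(F)F; 11, C[P+](c1ccccc1)(c1ccccc1)c1ccccc1.[Br-]
Why: The kinetically controlled HWE attacks only the unhindered C7 aldehyde and gives the (E)-α-bromoenoate, with C8 cis to CO2Me. A Wittig methylenation then converts the neopentyl-type C1 aldehyde into an inert vinyl group.

**Step 9**
Reactants: 12; 13 2-(iodomethyl)-4,4,5,5-tetramethyl-1,3,2-dioxaborolane
Product: 14 methyl (2Z,4R,6R)-6-methyl-2-[(pinacolboryl)methyl]-4-(tigloyloxy)-6-(triethylsilyloxy)octa-2,7-dienoate
Conditions: 13, Zn dust, THF (forms IZnCH2Bpin); Pd(PPh3)4 (5 mol %), THF, rt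
Reagents that add atoms: 13, ICB1OC(C)(C)C(C)(C)O1
Why: Negishi coupling of the α-bromoenoate proceeds with retention, which places CH2B trans to C8. The allyl-Bpin does not β-eliminate the C8 tiglate, unlike the corresponding allyl Cr, Zn or In species.

**Step 10**
Reactants: 15 but-2-yn-1-ol
Product: 16 (Z)-3-iodobut-2-en-1-ol
Conditions: Red-Al, Et2O, 0 °C → rt; EtOAc; I2, −78 °C
Reagents that add atoms: iodine, II
Why: Hydroxyl-directed trans-hydroalumination followed by iodinolysis gives the Z isomer only.

**Step 11**
Reactants: 16
Product: 17 (Z)-3-iodobut-2-enal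
Conditions: MnO2, CH2Cl2, rt, dark; used at once
Reagents that add atoms: none
Why: Neutral allylic oxidation preserves the Z geometry.

**Step 12**
Reactants: 14; 17
Product: 18 seco-lactone: trans-α-methylene-γ-butyrolactone carrying (Z)-2-iodoprop-1-enyl at C6 and the (8R)-tigloyloxy/(10R)-hydroxy-10-methyl vinyl chain at C7. The spatial arrangement matches the target; the CIP label at C6 reads S while iodine is present.
Conditions: Sc(OTf)3 (10 mol %), 4 Å MS, PhMe, −20 °C → rt; then HF·pyridine, THF, 0 °C
Reagents that add atoms: 17, O=C/C=C(/C)I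
Why: Lewis-acid-catalysed allylboration/lactonisation proceeds through a closed chair. CH2B trans to C8 gives the 6,7-anti adduct and hence the trans lactone. A(1,3) strain with the cis CO2Me holds H8 in the alkene plane, and the aldehyde adds anti to the bulky C9 branch, giving 7R and the target sense at C6. HF then removes the TES group.

**Step 13**
Reactants: 18; 19 (E)-crotonaldehyde
Product: 20, the E-enal (C1=C2–C3HO) derived from 18
Conditions: Hoveyda–Grubbs II (5 mol %), 19 (5 equiv), CH2Cl2, 40 °C
Reagents that add atoms: crotonaldehyde, C/C=C/C=O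
Why: Cross-metathesis of a tertiary allylic alcohol with an enal is E-selective. The α-methylene lactone, the tiglate and the trisubstituted vinyl iodide are spectator alkenes.

**Step 14**
Reactants: 20
Product: 21, the ten-membered 3-hydroxy-germacra-1E,4Z,11(13)-trien-6,12-olide (C3 epimers)
Conditions: undivided cell, Al(+)/Ni foam(−), CrCl3·3THF (20 mol %), NiCl2·dme/neocuproine (2 mol %), Cp2ZrCl2 (1.2 equiv), LiCl, Bu4NBF4, DMF, rt, constant current; 20 added by syringe pump (≤1 mM); aqueous serinate work-up
Reagents that add atoms: none
Why: Proposed new method: a catalytic electroreductive Ni/Cr (e-NHK) macrocyclisation in which the cathode regenerates Cr(II) and Ni(0); Ni(0) inserts into the C4–I bond with retention of Z geometry and transmetallates to Cr(III), and the alkenyl-Cr(III) adds 1,2 to the tethered enal while Cp2ZrCl2 releases the Cr alkoxide so that Cr turns over; the Cr(III)/Cr(II) potential is expected to lie well positive of the reduction potentials of the enal, α-methylene lactone and tiglate, and matching the feed rate to the current keeps the substrate dilute; the closest known reaction types are stoichiometric CrCl2/NiCl2 NHK macrocyclisations (including ten-membered germacranolides) and the intermolecular electrochemical NHK coupling, which to my knowledge has not been used to close a medium ring; the step forms C3–C4 and the carbocycle, and the new C3 stereocentre is erased in Step 15.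

**Step 15**
Reactants: 21
Product: 22 eupaheliangolide A
Conditions: Dess–Martin periodinane, NaHCO3, CH2Cl2, 0 °C, light excluded
Reagents that add atoms: none
Why: Buffered oxidation of the bis-allylic alcohol gives the cross-conjugated dienone. The tertiary OH is inert, and excluding light avoids 1E→1Z isomerisation followed by hemiketalisation.

## Compound list

| No. | Name | SMILES | Role |
|---|---|---|---|
| 1 | (R)-linalool | `C=C[C@](C)(O)CCC=C(C)C` | starting material |
| 2 | (R)-1-methylcyclopent-2-en-1-ol | `C1=C[C@](C)(O)CC1` | intermediate |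
| 3 | (R)-4-hydroxy-4-methylcyclopent-2-enone | `O=C1C=C[C@](C)(O)C1` | intermediate |
| 4 | (1R,4R)-1-methylcyclopent-2-ene-1,4-diol | `C1=C[C@](C)(O)C[C@H]1O` | intermediate |
| 5 | tiglic acid | `C/C=C(\C)C(=O)O` | starting material |
| 6 | mono-tiglate | `C1=C[C@](C)(O)C[C@H]1OC(=O)/C(C)=C/C` | intermediate |
| 7 | TES ether | `C1=C[C@](C)(O[Si](CC)(CC)CC)C[C@H]1OC(=O)/C(C)=C/C` | intermediate |
| 8 | dialdehyde | `O=C[C@](C)(O[Si](CC)(CC)CC)C[C@@H](OC(=O)/C(C)=C/C)C=O` | intermediate |
| 9 | methyl bis(trifluoroethyl)phosphonoacetate | `COC(=O)CP(=O)(OCC(F)(F)F)OCC(F)(F)F` | starting material |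
| 10 | bromophosphonoacetate | `COC(=O)C(Br)P(=O)(OCC(F)(F)F)OCC(F)(F)F` | intermediate |
| 11 | methyltriphenylphosphonium bromide | `C[P+](c1ccccc1)(c1ccccc1)c1ccccc1.[Br-]` | starting material |
| 12 | (E)-α-bromoenoate | `C=C[C@](C)(O[Si](CC)(CC)CC)C[C@@H](OC(=O)/C(C)=C/C)/C=C(/Br)C(=O)OC` | intermediate |
| 13 | ICH2Bpin | `ICB1OC(C)(C)C(C)(C)O1` | starting material |
| 14 | (Z)-allylboronate | `C=C[C@](C)(O[Si](CC)(CC)CC)C[C@@H](OC(=O)/C(C)=C/C)/C=C(/CB1OC(C)(C)C(C)(C)O1)C(=O)OC` | intermediate |
| 15 | but-2-yn-1-ol | `CC#CCO` | starting material |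
| 16 | (Z)-3-iodobut-2-en-1-ol | `OC/C=C(/C)I` | intermediate |
| 17 | (Z)-3-iodobut-2-enal | `O=C/C=C(/C)I` | intermediate |
| 18 | seco-lactone (vinyl / vinyl iodide) | `C=C1C(=O)O[C@H](/C=C(/C)I)[C@H]1[C@H](OC(=O)/C(C)=C/C)C[C@@](C)(O)C=C` | intermediate |
| 19 | (E)-crotonaldehyde | `C/C=C/C=O` | starting material |
| 20 | seco-enal | `C=C1C(=O)O[C@H](/C=C(/C)I)[C@H]1[C@H](OC(=O)/C(C)=C/C)C[C@@](C)(O)/C=C/C=O` | intermediate |
| 21 | macrocyclic C3 alcohol | `C=C1C(=O)O[C@@H]2/C=C(/C)C(O)/C=C/[C@](C)(O)C[C@@H](OC(=O)/C(C)=C/C)[C@@H]12` | intermediate |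
| 22 | eupaheliangolide A | `C=C1C(=O)O[C@@H]2/C=C(/C)C(=O)/C=C/[C@](C)(O)C[C@@H](OC(=O)/C(C)=C/C)[C@@H]12` | target |

## Step count
- Total steps: 15.
- Longest linear sequence: 12 (Steps 1–6, 8, 9, 12–15).

## Steps most likely to fail
1. **Step 14 (proposed e-NHK macrocyclisation).** The risks are oligomerisation, proto-deiodination and poor Cr turnover at high dilution.
   - Fallback (known chemistry, different closure): couple 18 with acrolein by a stoichiometric CrCl2/NiCl2 NHK reaction.
   - Oxidise with DMP to the divinyl-type ketone.
   - Close the ring at C1=C2 by Grubbs-II ring-closing metathesis with the vinyl carbinol.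
2. **Step 12 (allylboration).** The risks are low facial selectivity at C7, a sluggish ester-deactivated boronate, and Lewis-acid lability of the tertiary allylic silyl ether and of iodoenal 17.
   - Fallback: form C7–C11 instead, under polar Felkin–Anh control, carrying C8–O as a TBS ether.
   - Wittig-homologate the C7 aldehyde to the E-enal, then add isopropenyl cuprate/TMSCl anti to C8–O.
   - Carry out Rubottom hydroxylation at C6 and Stork–Zhao iodo-olefination at C5.
   - Convert the isopropenyl methyl into the α-methylene lactone with SeO2/MnO2, and install the tiglate last.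
3. **Step 2 (allylic oxidation of the free tertiary allylic alcohol).** The risks are low conversion, dehydration and retro-aldol racemisation of 3.
   - Fallback: silylate 2 first, then oxidise with CrO3·3,5-dimethylpyrazole.
   - Reduce under Luche conditions anti to the OTES group to give the cis alcohol.
   - Esterify with tiglic acid under Mitsunobu conditions (inversion at C8), which gives 7 directly.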